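**Assumption:** the SMILES is read as the cis-(2R,3R)-2,3-dihydrobenzofuran carrying an (S)-1-acetoxyethyl group at C5; both enantiomers of the Shi ketone and the Ru–TsDPEN catalyst are treated as purchasable catalysts.

**Retrosynthetic overview**
1. Target ⇐ allylic C–H oxidation of the isopropenyl methyl (CH3 → CHO, SeO2) on the fully esterified isopropenyl compound, echoing the late oxidase step.
2. (S)-1-Acetoxyethyl group ⇐ asymmetric transfer hydrogenation of the aryl methyl ketone, then acetylation.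
3. cis-C3 isovalerate ⇐ Mitsunobu reaction of the trans-3-ol with isovaleric acid (esterification and C3 inversion in one step).
4. Dihydrofuran ring (the only ring made; the benzene ring is bought) ⇐ phenol-onto-side-chain-epoxide closure as in the biogenesis of tremetone/toxol benzofurans, but run on the dehydroprenyl (dienyl) phenol: asymmetric monoepoxidation and 5-endo opening of the vinyl epoxide set C2 and C3 together.
5. Dienylphenol ⇐ one-pot hydroboration/Suzuki coupling of 2-methylbut-1-en-3-yne with 3'-bromo-4'-hydroxyacetophenone.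

**Route**

Step 1
Reactants: 1 1-(3-bromo-4-hydroxyphenyl)ethanone; 2 2-methylbut-1-en-3-yne; 3 pinacolborane
Product: 5 (E)-1-[4-hydroxy-3-(3-methylbuta-1,3-dien-1-yl)phenyl]ethanone, via dienyl pinacol boronate 4 (not isolated)
Conditions: 2 (1.5 equiv), 3 (1.4 equiv), Cp2Zr(H)Cl (5 mol%), Et3N (10 mol%), neat, sealed, 25–40 °C; then 1, Pd(dppf)Cl2 (3 mol%), K3PO4 (3 equiv), 1,4-dioxane/H2O, 80 °C
Reagents that add atoms: none
Why: Zr-catalysed syn-hydroboration of the terminal alkyne gives the (E)-alkenylboronate (the 1,1-disubstituted alkene is untouched), and Suzuki–Miyaura coupling retains the olefin geometry and tolerates the free phenol and the ketone; no stereocentre is formed.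

Step 2
Reactants: 5 (E)-1-[4-hydroxy-3-(3-methylbuta-1,3-dien-1-yl)phenyl]ethanone
Product: 7 1-[(2R,3S)-3-hydroxy-2-(prop-1-en-2-yl)-2,3-dihydro-1-benzofuran-5-yl]ethanone, via vinyl epoxide 6 (not isolated)
Conditions: ent-Shi ketone (L-fructose-derived, 30 mol%), Oxone (1.4 equiv), K2CO3, Bu4NHSO4 (cat.), MeCN/DMM–aq. Na2B4O7/EDTA buffer (pH ≈ 10.5), −5 → 0 °C; then rt
Reagents that add atoms: Oxone (potassium peroxymonosulfate), [K+].OOS(=O)(=O)[O-]
Why: Proposed new method: the chiral dioxirane epoxidises only the electron-rich trans-disubstituted styrenyl C=C (the 1,1-disubstituted terminus is a poor substrate) to give the (2S,3S)-vinyl epoxide 6, the mirror image of the (R,R) sense the D-fructose ketone gives with trans-β-substituted styrenes; at pH ≈ 10.5 the ortho-phenoxide then opens the epoxide at the allylic carbon in a 5-endo SN2 step (4-exo attack at the benzylic carbon is impossible), so C3 keeps the epoxide configuration (S) and C2 is inverted to R, giving the trans-3-hydroxy-2-isopropenyl ring; closest known reactions are Shi monoepoxidation of conjugated dienes, 5-endo closure of 3,4-epoxy alcohols and of the o-oxiranyl phenoxides formed in Corey–Chaykovsky reactions of salicylaldehydes (which give benzofuran-3-ols), and the biogenetic prenylphenol-epoxide cyclisation.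

Step 3
Reactants: 7 1-[(2R,3S)-3-hydroxy-2-(prop-1-en-2-yl)-2,3-dihydro-1-benzofuran-5-yl]ethanone; 8 3-methylbutanoic acid (isovaleric acid)
Product: 9 (2R,3R)-5-acetyl-2-(prop-1-en-2-yl)-2,3-dihydro-1-benzofuran-3-yl 3-methylbutanoate
Conditions: 8 (1.5 equiv), PPh3, DIAD, toluene, −20 → 0 °C
Reagents that add atoms: none
Why: Mitsunobu esterification: the only free hydroxyl is activated as the alkoxyphosphonium and displaced by isovalerate in an SN2 step with inversion at C3 (S → R), turning the trans-alcohol into the cis-ester; the syn C2–H/C3–O arrangement of 7 blocks anti-elimination to the benzofuran and the acetyl group para to the ring oxygen tempers ionisation at C3.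

Step 4
Reactants: 9 (2R,3R)-5-acetyl-2-(prop-1-en-2-yl)-2,3-dihydro-1-benzofuran-3-yl 3-methylbutanoate
Product: 10 (2R,3R)-5-[(1S)-1-hydroxyethyl]-2-(prop-1-en-2-yl)-2,3-dihydro-1-benzofuran-3-yl 3-methylbutanoate
Conditions: RuCl[(S,S)-TsDPEN](p-cymene) (1 mol%), HCO2H/Et3N (5:2), CH2Cl2, 30 °C
Reagents that add atoms: none
Why: Noyori–Ikariya asymmetric transfer hydrogenation: the (S,S)-TsDPEN–Ru hydride reduces aryl methyl ketones to (S)-1-arylethanols under catalyst control remote from the ring stereocentres, while the ester and the isolated 1,1-disubstituted alkene are inert.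

Step 5
Reactants: 10 (2R,3R)-5-[(1S)-1-hydroxyethyl]-2-(prop-1-en-2-yl)-2,3-dihydro-1-benzofuran-3-yl 3-methylbutanoate
Product: 11 (2R,3R)-5-[(1S)-1-(acetyloxy)ethyl]-2-(prop-1-en-2-yl)-2,3-dihydro-1-benzofuran-3-yl 3-methylbutanoate
Conditions: Ac2O, pyridine, DMAP (cat.), CH2Cl2, 0 °C → rt
Reagents that add atoms: acetic anhydride, CC(=O)OC(C)=O
Why: DMAP-catalysed acylation of the only free hydroxyl proceeds with retention at the carbinol carbon, and the basic, non-ionising conditions leave both benzylic C–O bonds intact.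

Step 6
Reactants: 11 (2R,3R)-5-[(1S)-1-(acetyloxy)ethyl]-2-(prop-1-en-2-yl)-2,3-dihydro-1-benzofuran-3-yl 3-methylbutanoate
Product: 12 (2R,3R)-5-[(1S)-1-(acetyloxy)ethyl]-2-(3-oxoprop-1-en-2-yl)-2,3-dihydro-1-benzofuran-3-yl 3-methylbutanoate
Conditions: SeO2 (1.5 equiv), 1,4-dioxane (trace H2O), 80 °C
Reagents that add atoms: selenium dioxide, O=[Se]=O
Why: Riley allylic oxidation (ene reaction, [2,3]-sigmatropic shift, then further oxidation) converts the isopropenyl methyl into the α-substituted acrolein; in 1,1-disubstituted alkenes CH3 reacts in preference to the methine C2–H, no stereocentre is touched, and amine-free conditions avoid SN2′ loss of the aryloxide from the product enal.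

**Compound list**
1 | 1-(3-bromo-4-hydroxyphenyl)ethanone (3'-bromo-4'-hydroxyacetophenone) | CC(=O)c1ccc(O)c(Br)c1 | starting material
2 | 2-methylbut-1-en-3-yne | C=C(C)C#C | starting material
3 | pinacolborane (4,4,5,5-tetramethyl-1,3,2-dioxaborolane) | B1OC(C)(C)C(C)(C)O1 | starting material
4 | (E)-4,4,5,5-tetramethyl-2-(3-methylbuta-1,3-dien-1-yl)-1,3,2-dioxaborolane (dienyl pinacol boronate) | C=C(C)/C=C/B1OC(C)(C)C(C)(C)O1 | intermediate
5 | (E)-1-[4-hydroxy-3-(3-methylbuta-1,3-dien-1-yl)phenyl]ethanone | CC(=O)c1ccc(O)c(/C=C/C(C)=C)c1 | intermediate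
6 | 1-{4-hydroxy-3-[(2S,3S)-3-(prop-1-en-2-yl)oxiran-2-yl]phenyl}ethanone (trans vinyl epoxide) | C=C(C)[C@@H]1O[C@H]1c1cc(C(C)=O)ccc1O | intermediate
7 | 1-[(2R,3S)-3-hydroxy-2-(prop-1-en-2-yl)-2,3-dihydro-1-benzofuran-5-yl]ethanone (trans-3-ol, toxol skeleton) | C=C(C)[C@H]1Oc2ccc(C(C)=O)cc2[C@@H]1O | intermediate
8 | 3-methylbutanoic acid (isovaleric acid) | CC(C)CC(=O)O | starting material
9 | (2R,3R)-5-acetyl-2-(prop-1-en-2-yl)-2,3-dihydro-1-benzofuran-3-yl 3-methylbutanoate (cis) | C=C(C)[C@H]1Oc2ccc(C(C)=O)cc2[C@H]1OC(=O)CC(C)C | intermediate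
10 | (2R,3R)-5-[(1S)-1-hydroxyethyl]-2-(prop-1-en-2-yl)-2,3-dihydro-1-benzofuran-3-yl 3-methylbutanoate | C=C(C)[C@H]1Oc2ccc([C@H](C)O)cc2[C@H]1OC(=O)CC(C)C | intermediate
11 | (2R,3R)-5-[(1S)-1-(acetyloxy)ethyl]-2-(prop-1-en-2-yl)-2,3-dihydro-1-benzofuran-3-yl 3-methylbutanoate | C=C(C)[C@H]1Oc2ccc([C@H](C)OC(C)=O)cc2[C@H]1OC(=O)CC(C)C | intermediate
12 | (2R,3R)-5-[(1S)-1-(acetyloxy)ethyl]-2-(3-oxoprop-1-en-2-yl)-2,3-dihydro-1-benzofuran-3-yl 3-methylbutanoate (CNP0252902.1) | C=C(C=O)[C@H]1Oc2ccc([C@H](C)OC(C)=O)cc2[C@H]1OC(=O)CC(C)C | target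

**Step count**
Total steps: 6. Longest linear sequence: 6 (1/2/3 → 5 → 7 → 9 → 10 → 11 → 12).

**Three steps most likely to fail, with fallbacks**

Step 2, the epoxidation/cyclisation cascade, is the riskiest. The free phenoxide may be attacked by the oxidant (ring oxidation, Dakin-type cleavage of the aryl ketone). The o-phenoxide epoxide may also open at the benzylic carbon to an o-quinone methide, which would scramble or hydrate C3. The fallback separates oxidation from ring closure and keeps the phenol masked while oxidant and water are present. It sets out from 5, which is silylated (TIPSCl, imidazole, DMF) to (E)-1-{3-(3-methylbuta-1,3-dien-1-yl)-4-[tri(propan-2-yl)silyloxy]phenyl}ethanone F1. Shi epoxidation of this neutral, non-phenolic diene with the same ent-ketone gives the isolable 1-{3-[(2S,3S)-3-(prop-1-en-2-yl)oxiran-2-yl]-4-[tri(propan-2-yl)silyloxy]phenyl}ethanone F2. TBAF in dry THF at −20 °C then releases the phenoxide of 6 under aprotic, oxidant-free conditions, where it closes by the same invertive 5-endo opening, and the route is rejoined at 7.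

Step 3, the Mitsunobu inversion, comes next. Isovaleric acid is a weak Mitsunobu acid, and the activated benzylic C3 may ionise, giving retention or dehydration to the 2-isopropenylbenzofuran. The fallback decouples inversion from installation of the isovalerate. It sets out from 7, which is inverted with the much more acidic 4-nitrobenzoic acid (PPh3, DIAD, toluene) to (2R,3R)-5-acetyl-2-(prop-1-en-2-yl)-2,3-dihydro-1-benzofuran-3-yl 4-nitrobenzoate F3. Mild methanolysis (K2CO3, MeOH, 0 °C) gives the cis-alcohol 1-[(2R,3R)-3-hydroxy-2-(prop-1-en-2-yl)-2,3-dihydro-1-benzofuran-5-yl]ethanone F4. Acylation with retention (isovaleric anhydride, DMAP, pyridine) rejoins the route at 9.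

Step 6, the one-step Riley oxidation, is the third. Hot selenous acid may give incomplete oxidation, attack C2–H, or solvolyse the p-alkoxybenzylic acetate. The fallback splits the four-electron oxidation into two mild two-electron steps. It sets out from 11, which is hydroxylated at room temperature with catalytic SeO2 and t-BuOOH in CH2Cl2 to the allylic alcohol (2R,3R)-5-[(1S)-1-(acetyloxy)ethyl]-2-(3-hydroxyprop-1-en-2-yl)-2,3-dihydro-1-benzofuran-3-yl 3-methylbutanoate F5. Oxidation with activated MnO2 (CH2Cl2, rt) then gives the enal, arriving at 12.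

**Further compounds**
F1 | step 2 | (E)-1-{3-(3-methylbuta-1,3-dien-1-yl)-4-[tri(propan-2-yl)silyloxy]phenyl}ethanone | CC(=O)c1ccc(O[Si](C(C)C)(C(C)C)C(C)C)c(/C=C/C(C)=C)c1
F2 | step 2 | 1-{3-[(2S,3S)-3-(prop-1-en-2-yl)oxiran-2-yl]-4-[tri(propan-2-yl)silyloxy]phenyl}ethanone | C=C(C)[C@@H]1O[C@H]1c1cc(C(C)=O)ccc1O[Si](C(C)C)(C(C)C)C(C)C
F3 | step 3 | (2R,3R)-5-acetyl-2-(prop-1-en-2-yl)-2,3-dihydro-1-benzofuran-3-yl 4-nitrobenzoate | C=C(C)[C@H]1Oc2ccc(C(C)=O)cc2[C@H]1OC(=O)c1ccc(cc1)[N+](=O)[O-]
F4 | step 3 | 1-[(2R,3R)-3-hydroxy-2-(prop-1-en-2-yl)-2,3-dihydro-1-benzofuran-5-yl]ethanone | C=C(C)[C@H]1Oc2ccc(C(C)=O)cc2[C@H]1O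
F5 | step 6 | (2R,3R)-5-[(1S)-1-(acetyloxy)ethyl]-2-(3-hydroxyprop-1-en-2-yl)-2,3-dihydro-1-benzofuran-3-yl 3-methylbutanoate | C=C(CO)[C@H]1Oc2ccc([C@H](C)OC(C)=O)cc2[C@H]1OC(=O)CC(C)C
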